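**Plan**

Numbering: chain C1 (CH2OH) to C16 (CH2OAc); C6 is the carbinol carbon, C7 the quaternary carbon on ring oxygen O7, C10=C11 the ring alkene, C20 the lactone carbonyl.
Cuts: C11–C12 (sp2–sp3 Negishi coupling), C5–C6 (Grignard addition to a C6 aldehyde), and inside the ring both bonds of C11 (C20–C11 and C11–C10), which removes one ring carbon.
Enabling feature: the lactone ring O7–C20–C11–C10–C9–C8–C7 is the six-membered enol ether ring O7–C20=C10–C9–C8–C7 with C11 slipped in between C20 and C10, and C7 with its methyl group is the carbinol carbon of (R)-linalool.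
Forward order: linalool → dihydropyran (the only ring made by cyclisation) → one-carbon ring expansion to the bromo-oxepine → lactone → C6 aldehyde → C1–C5 added at C6 → C12–C16 joined at C11 → desilylation.
Stereochemistry: C7 from (R)-linalool; C6 by (S)-Me-CBS reduction of the C6 ketone; C2=C3 (Z) bought with (2Z)-3-methylpent-2-en-4-yn-1-ol; C14=C15 (Z) by Still–Gennari olefination; C10=C11 cis by the ring.

Key step: step 4

Assumption: the (R)-(−)-linalool used is of high enantiomeric purity, because C7 is carried over from it unchanged and no later step can upgrade it.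

**Route**

Step 1
Reactants: 1 (R)-(−)-linalool
Product: 3 (5R)-5-ethenyl-5-methyloxolan-2-ol (both anomers), via hydroxy aldehyde 2 (not isolated)
Conditions: O3, CH2Cl2/MeOH, −78 °C (Sudan Red 7B end point); then Me2S, −78 °C to rt
Reagents that add atoms: ozone, [O-][O+]=O
Why: Ozonolysis with reductive work-up is chemoselective because electrophilic ozone cleaves the electron-rich trisubstituted isopropylidene alkene far faster than the monosubstituted vinyl group, and the freed 4-hydroxy aldehyde 2 closes spontaneously to the five-membered lactol 3 without touching the carbinol stereocentre.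

Step 2
Reactants: 3 (5R)-5-ethenyl-5-methyloxolan-2-ol
Product: 4 (3R)-3-methylhept-1-en-6-yn-3-ol
Conditions: dimethyl (1-diazo-2-oxopropyl)phosphonate, K2CO3, MeOH, 0 °C to rt
Reagents that add atoms: dimethyl (1-diazo-2-oxopropyl)phosphonate, CC(=O)C(=[N+]=[N-])P(=O)(OC)OC
Why: Ohira–Bestmann form of the Seyferth–Gilbert homologation, well established for lactols: carbonate in methanol opens the lactol to its aldehyde and deacylates the reagent to the diazomethylphosphonate anion, whose olefination, loss of N2 and 1,2-hydride shift give the terminal alkyne that becomes C20; the stereocentre is not involved.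

Step 3
Reactants: 4 (3R)-3-methylhept-1-en-6-yn-3-ol
Product: 5 (2R)-2-ethenyl-2-methyl-3,4-dihydro-2H-pyran
Conditions: W(CO)6 (25 mol%), Et3N, THF, hν (350 nm), 60 °C
Reagents that add atoms: none
Why: Tungsten-catalysed endo cycloisomerisation of a 4-alkyn-1-ol: photolysis gives a W(CO)5 fragment that turns the terminal alkyne into a tungsten vinylidene, the tertiary hydroxyl adds to its electrophilic carbon in the 6-endo sense and protodemetalation in the amine-buffered medium releases the cyclic enol ether, with C7 untouched.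

Step 4
Reactants: 5 (2R)-2-ethenyl-2-methyl-3,4-dihydro-2H-pyran; 6 bromoform
Product: 8 (7R)-3-bromo-7-ethenyl-2-methoxy-7-methyl-2,5,6,7-tetrahydrooxepine (both epimers at the acetal carbon), via dibromocyclopropane 7 (not isolated)
Conditions: CHBr3, 50% aq NaOH, BnEt3NCl (cat.), CH2Cl2, 0 °C to rt; crude 7, then Ag2CO3, MeOH, reflux, dark
Reagents that add atoms: methanol, CO
Why: Dibromocarbene, formed by α-elimination from bromoform at the phase boundary, adds in a concerted [2+1] fashion to the electron-rich enol ether C20=C10 of 5 and so closes the cyclopropane of 7, forming C20–C11 and C11–C10 with both bromines on C11. Ag+ then removes the endo bromide while the C20–C10 bond opens in a disrotatory two-electron electrocyclic process, so the seven-membered ring arises by expansion of the six-membered ring and not by a cyclisation; the 2-bromoallyl cation is an oxocarbenium ion at C20 and is captured there by methanol. This is the known sequence of dihalocarbene addition and silver-assisted opening that converts glycals and simple dihydropyrans into 2-alkoxy-3-halo-tetrahydrooxepines. No lasting stereocentre is created: the two cyclopropane centres vanish on opening, the acetal carbon forms as both epimers and is oxidised in step 5, and C7 is a spectator. The carbene must choose the enol ether over the vinyl group, which the donor oxygen secures against an alkene that is electron-poor and flanked by a quaternary carbon when only a slight excess of bromoform is used. The endo bromide must be the one that leaves, which the ring fusion enforces because only that mode (Woodward–Hoffmann–DePuy rule) turns the ring bonds inward and gives the cis C10=C11 alkene that a seven-membered ring can hold, leaving the exo bromine on C11 for the later coupling.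

Step 5
Reactants: 8 (7R)-3-bromo-7-ethenyl-2-methoxy-7-methyl-2,5,6,7-tetrahydrooxepine
Product: 10 (7R)-3-bromo-7-ethenyl-7-methyl-6,7-dihydrooxepin-2(5H)-one, via lactol 9 (not isolated)
Conditions: CrO3, H2SO4, H2O/acetone, 0 °C
Reagents that add atoms: water, O
Why: Jones oxidation of a lactol methyl ether: aqueous acid exchanges methoxy for hydroxy through the allylic oxocarbenium ion and lactol 9 is oxidised as its chromate ester by hexavalent chromium to the conjugated lactone, so both acetal epimers converge while the vinyl group, the vinyl bromide and the quaternary C7 offer no oxidisable C–H or O–H bond.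

Step 6
Reactants: 10 (7R)-3-bromo-7-ethenyl-7-methyl-6,7-dihydrooxepin-2(5H)-one
Product: 11 (2R)-6-bromo-2-methyl-7-oxo-2,3,4,7-tetrahydrooxepine-2-carbaldehyde
Conditions: O3, CH2Cl2/MeOH, −78 °C (Sudan Red 7B end point); then Me2S, −78 °C to rt
Reagents that add atoms: ozone, [O-][O+]=O
Why: Chemoselective ozonolysis with reductive work-up: the monosubstituted vinyl group reacts with ozone much faster than the ring alkene, which is deactivated by both the lactone carbonyl and the bromine, and the new C6 aldehyde cannot epimerise because C7 is quaternary.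

Step 7
Reactants: 12 (2Z)-3-methylpent-2-en-4-yn-1-ol
Product: 13 tert-butyl(dimethyl){[(2Z)-3-methylpent-2-en-4-yn-1-yl]oxy}silane
Conditions: TBSCl, imidazole, CH2Cl2, 0 °C to rt
Reagents that add atoms: tert-butyl(chloro)dimethylsilane, CC(C)(C)[Si](C)(C)Cl
Why: Standard imidazole-promoted silylation of a primary allylic alcohol, to which the (Z)-alkene and the terminal alkyne are inert.

Step 8
Reactants: 13 tert-butyl(dimethyl){[(2Z)-3-methylpent-2-en-4-yn-1-yl]oxy}silane
Product: 14 tert-butyl(dimethyl){[(2Z)-3-methylpenta-2,4-dien-1-yl]oxy}silane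
Conditions: H2 (1 atm), Pd/CaCO3 poisoned with Pb(OAc)2 (Lindlar catalyst), quinoline, hexane, rt
Reagents that add atoms: none
Why: Lindlar semihydrogenation: on the poisoned catalyst the terminal alkyne binds and is reduced much faster than any alkene, which gives the vinyl group while the trisubstituted (Z)-alkene keeps its geometry.

Step 9
Reactants: 14 tert-butyl(dimethyl){[(2Z)-3-methylpenta-2,4-dien-1-yl]oxy}silane
Product: 16 (3Z)-5-{[tert-butyl(dimethyl)silyl]oxy}-3-methylpent-3-en-1-ol, via alkylborane 15 (not isolated)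
Conditions: 9-BBN, THF, 0 °C to rt; then NaOH, H2O2, H2O, 0 °C
Reagents that add atoms: hydrogen peroxide, OO
Why: Hydroboration–oxidation: the bulky dialkylborane adds only to the monosubstituted terminal alkene of the diene with boron on the terminal carbon, the trisubstituted alkene being too hindered, and alkaline peroxide replaces boron by hydroxyl with retention to give the homoallylic alcohol (C5).

Step 10
Reactants: 16 (3Z)-5-{[tert-butyl(dimethyl)silyl]oxy}-3-methylpent-3-en-1-ol
Product: 17 {[(2Z)-5-bromo-3-methylpent-2-en-1-yl]oxy}(tert-butyl)dimethylsilane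
Conditions: CBr4, PPh3, CH2Cl2, 0 °C
Reagents that add atoms: tetrabromomethane, BrC(Br)(Br)Br
Why: Appel reaction: the alkoxyphosphonium ion formed from PPh3 and CBr4 is displaced by bromide in an SN2 step at the unhindered primary carbon under nearly neutral conditions that spare the silyl ether and the alkene geometry.

Step 11
Reactants: 17 {[(2Z)-5-bromo-3-methylpent-2-en-1-yl]oxy}(tert-butyl)dimethylsilane; 11 (2R)-6-bromo-2-methyl-7-oxo-2,3,4,7-tetrahydrooxepine-2-carbaldehyde
Product: 19 (7R)-3-bromo-7-[(4Z)-6-{[tert-butyl(dimethyl)silyl]oxy}-1-hydroxy-4-methylhex-4-en-1-yl]-7-methyl-6,7-dihydrooxepin-2(5H)-one (both C6 epimers), via Grignard reagent 18 (not isolated)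
Conditions: 17, Mg, THF, rt to 40 °C; then 11, THF, −78 °C; aq NH4Cl
Reagents that add atoms: none
Why: Grignard addition: the homoallylic magnesium reagent 18 should add to the aldehyde, by far the most electrophilic carbonyl, at −78 °C faster than it attacks the hindered conjugated lactone or exchanges with the vinyl bromide, and the new C6 centre forms without reliable control and is erased in step 12.

Step 12
Reactants: 19 (7R)-3-bromo-7-[(4Z)-6-{[tert-butyl(dimethyl)silyl]oxy}-1-hydroxy-4-methylhex-4-en-1-yl]-7-methyl-6,7-dihydrooxepin-2(5H)-one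
Product: 20 (7R)-3-bromo-7-[(4Z)-6-{[tert-butyl(dimethyl)silyl]oxy}-4-methylhex-4-enoyl]-7-methyl-6,7-dihydrooxepin-2(5H)-one
Conditions: Dess–Martin periodinane, NaHCO3, CH2Cl2, 0 °C to rt
Reagents that add atoms: none
Why: Dess–Martin oxidation of the secondary alcohol under buffered, non-acidic conditions converges both C6 epimers to the ketone, with the silyl ether, lactone and vinyl bromide inert and no α-hydrogen at C7.

Step 13
Reactants: 20 (7R)-3-bromo-7-[(4Z)-6-{[tert-butyl(dimethyl)silyl]oxy}-4-methylhex-4-enoyl]-7-methyl-6,7-dihydrooxepin-2(5H)-one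
Product: 21 (7R)-3-bromo-7-[(1R,4Z)-6-{[tert-butyl(dimethyl)silyl]oxy}-1-hydroxy-4-methylhex-4-en-1-yl]-7-methyl-6,7-dihydrooxepin-2(5H)-one
Conditions: (S)-2-methyl-CBS-oxazaborolidine (20 mol%), BH3·SMe2, THF, −30 °C; MeOH
Reagents that add atoms: none
Why: Corey–Bakshi–Shibata reduction: the ketone binds to the ring boron of the (S)-oxazaborolidine anti to its bulky quaternary C7 side and cis to the slim C5 methylene, and the nitrogen-bound borane delivers hydride through a six-membered transition state to the Si face of C6, which sets (6R) under catalyst control in the sense known for tert-alkyl methyl ketones, while at low temperature ketone reduction should outrun hydroboration of the trisubstituted alkene.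

Step 14
Reactants: 22 3-{[tert-butyl(dimethyl)silyl]oxy}propanal; 23 ethyl 2-[bis(2,2,2-trifluoroethoxy)phosphoryl]propanoate
Product: 25 ethyl (2Z)-5-{[tert-butyl(dimethyl)silyl]oxy}-2-methylpent-2-enoate, via potassium phosphonate carbanion 24 (not isolated)
Conditions: 23, KN(SiMe3)2, 18-crown-6, THF, −78 °C; then 22, −78 °C
Reagents that add atoms: none
Why: Still–Gennari variant of the Horner–Wadsworth–Emmons olefination: the electron-poor trifluoroethyl phosphonate and the crown-ether-separated potassium ion make elimination from the kinetically formed adduct faster than its equilibration, so the (Z)-trisubstituted enoate with the ester cis to the chain is expected.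

Step 15
Reactants: 25 ethyl (2Z)-5-{[tert-butyl(dimethyl)silyl]oxy}-2-methylpent-2-enoate
Product: 26 (2Z)-5-{[tert-butyl(dimethyl)silyl]oxy}-2-methylpent-2-en-1-ol
Conditions: iBu2AlH, CH2Cl2, −78 °C
Reagents that add atoms: none
Why: Diisobutylaluminium hydride reduces the conjugated ester in the 1,2-sense through the aldehyde to the allylic alcohol without touching the silyl ether or the alkene geometry.

Step 16
Reactants: 26 (2Z)-5-{[tert-butyl(dimethyl)silyl]oxy}-2-methylpent-2-en-1-ol
Product: 27 (2Z)-5-{[tert-butyl(dimethyl)silyl]oxy}-2-methylpent-2-en-1-yl acetate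
Conditions: Ac2O, pyridine, DMAP (cat.), CH2Cl2, 0 °C to rt
Reagents that add atoms: acetic anhydride, CC(=O)OC(C)=O
Why: Nucleophile-catalysed acetylation of the primary allylic alcohol installs the C16 acetate of the target already at the fragment stage.

Step 17
Reactants: 27 (2Z)-5-{[tert-butyl(dimethyl)silyl]oxy}-2-methylpent-2-en-1-yl acetate
Product: 28 (2Z)-5-hydroxy-2-methylpent-2-en-1-yl acetate
Conditions: HF·pyridine, pyridine, THF, 0 °C to rt
Reagents that add atoms: none
Why: Pyridine-buffered HF cleaves the primary silyl ether through Si–F bond formation and leaves the allylic acetate intact, which basic fluoride or methanolic acid might not.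

Step 18
Reactants: 28 (2Z)-5-hydroxy-2-methylpent-2-en-1-yl acetate
Product: 29 (2Z)-5-iodo-2-methylpent-2-en-1-yl acetate
Conditions: I2, PPh3, imidazole, CH2Cl2, 0 °C
Reagents that add atoms: iodine, II
Why: Appel-type iodination: the iodophosphonium species activates the primary alcohol and iodide displaces it by SN2, with imidazole buffering the acid so that the acetate and the alkene geometry survive.

Step 19
Reactants: 29 (2Z)-5-iodo-2-methylpent-2-en-1-yl acetate; 21 (7R)-3-bromo-7-[(1R,4Z)-6-{[tert-butyl(dimethyl)silyl]oxy}-1-hydroxy-4-methylhex-4-en-1-yl]-7-methyl-6,7-dihydrooxepin-2(5H)-one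
Product: 31 (2Z)-5-{(7R)-7-[(1R,4Z)-6-{[tert-butyl(dimethyl)silyl]oxy}-1-hydroxy-4-methylhex-4-en-1-yl]-7-methyl-2-oxo-2,5,6,7-tetrahydrooxepin-3-yl}-2-methylpent-2-en-1-yl acetate, via alkylzinc iodide 30 (not isolated)
Conditions: 29, Zn (activated with BrCH2CH2Br and Me3SiCl), DMF, rt; then 21, PdCl2(dppf) (5 mol%), THF/DMF, rt to 40 °C
Reagents that add atoms: none
Why: Negishi sp2–sp3 cross-coupling: zinc inserts into the primary C–I bond to give the ester-tolerant alkylzinc iodide 30, oxidative addition of zerovalent palladium into the activated C11–Br bond of the α-bromo enoate is fast, the wide-bite-angle dppf ligand favours reductive elimination over β-hydride elimination, and an alkylzinc halide used in excess is a weak enough base to pass the free C6 hydroxyl, the lactone and the acetate.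

Step 20
Reactants: 31 (2Z)-5-{(7R)-7-[(1R,4Z)-6-{[tert-butyl(dimethyl)silyl]oxy}-1-hydroxy-4-methylhex-4-en-1-yl]-7-methyl-2-oxo-2,5,6,7-tetrahydrooxepin-3-yl}-2-methylpent-2-en-1-yl acetate
Product: 32 (2Z)-5-{(7R)-7-[(1R,4Z)-1,6-dihydroxy-4-methylhex-4-en-1-yl]-7-methyl-2-oxo-2,5,6,7-tetrahydrooxepin-3-yl}-2-methylpent-2-en-1-yl acetate (CNP0286404.1)
Conditions: HF·pyridine, pyridine, THF, 0 °C
Reagents that add atoms: none
Why: Buffered HF·pyridine removes the primary allylic silyl ether through Si–F bond formation under conditions too mild to cleave the acetate, open the lactone or cause acyl migration to the neighbouring C6 hydroxyl, which delivers the target.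

**Compound list**

1 | (R)-(−)-linalool, (3R)-3,7-dimethylocta-1,6-dien-3-ol | CC(C)=CCC[C@](C)(C=C)O | starting material
2 | (4R)-4-hydroxy-4-methylhex-5-enal | O=CCC[C@](C)(C=C)O | intermediate (not isolated)
3 | (5R)-5-ethenyl-5-methyloxolan-2-ol (both anomers) | OC1CC[C@](C)(C=C)O1 | intermediate
4 | (3R)-3-methylhept-1-en-6-yn-3-ol | C#CCC[C@](C)(C=C)O | intermediate
5 | (2R)-2-ethenyl-2-methyl-3,4-dihydro-2H-pyran | C1=CCC[C@](C)(C=C)O1 | intermediate
6 | bromoform | BrC(Br)Br | starting material
7 | (3R)-7,7-dibromo-3-ethenyl-3-methyl-2-oxabicyclo[4.1.0]heptane (both cis-fused diastereomers) | BrC1(Br)C2CC[C@](C)(C=C)OC12 | intermediate (not isolated)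
8 | (7R)-3-bromo-7-ethenyl-2-methoxy-7-methyl-2,5,6,7-tetrahydrooxepine (both epimers at C2) | COC1C(Br)=CCC[C@](C)(C=C)O1 | intermediate
9 | (7R)-3-bromo-7-ethenyl-7-methyl-2,5,6,7-tetrahydrooxepin-2-ol (both epimers at C2) | OC1C(Br)=CCC[C@](C)(C=C)O1 | intermediate (not isolated)
10 | (7R)-3-bromo-7-ethenyl-7-methyl-6,7-dihydrooxepin-2(5H)-one | O=C1C(Br)=CCC[C@](C)(C=C)O1 | intermediate
11 | (2R)-6-bromo-2-methyl-7-oxo-2,3,4,7-tetrahydrooxepine-2-carbaldehyde | O=C1C(Br)=CCC[C@](C)(C=O)O1 | intermediate
12 | (2Z)-3-methylpent-2-en-4-yn-1-ol | C#C/C(C)=C\CO | starting material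
13 | tert-butyl(dimethyl){[(2Z)-3-methylpent-2-en-4-yn-1-yl]oxy}silane | C#C/C(C)=C\CO[Si](C)(C)C(C)(C)C | intermediate
14 | tert-butyl(dimethyl){[(2Z)-3-methylpenta-2,4-dien-1-yl]oxy}silane | C=C/C(C)=C\CO[Si](C)(C)C(C)(C)C | intermediate
15 | 9-[(3Z)-5-{[tert-butyl(dimethyl)silyl]oxy}-3-methylpent-3-en-1-yl]-9-borabicyclo[3.3.1]nonane | CC(C)(C)[Si](C)(C)OC/C=C(C)\CCB1C2CCCC1CCC2 | intermediate (not isolated)
16 | (3Z)-5-{[tert-butyl(dimethyl)silyl]oxy}-3-methylpent-3-en-1-ol | CC(C)(C)[Si](C)(C)OC/C=C(C)\CCO | intermediate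
17 | {[(2Z)-5-bromo-3-methylpent-2-en-1-yl]oxy}(tert-butyl)dimethylsilane | CC(C)(C)[Si](C)(C)OC/C=C(C)\CCBr | intermediate
18 | bromido[(3Z)-5-{[tert-butyl(dimethyl)silyl]oxy}-3-methylpent-3-en-1-yl]magnesium | CC(C)(C)[Si](C)(C)OC/C=C(C)\CC[Mg]Br | intermediate (not isolated)
19 | (7R)-3-bromo-7-[(4Z)-6-{[tert-butyl(dimethyl)silyl]oxy}-1-hydroxy-4-methylhex-4-en-1-yl]-7-methyl-6,7-dihydrooxepin-2(5H)-one (both C6 epimers) | O=C1C(Br)=CCC[C@](C)(C(O)CC/C(C)=C\CO[Si](C)(C)C(C)(C)C)O1 | intermediate
20 | (7R)-3-bromo-7-[(4Z)-6-{[tert-butyl(dimethyl)silyl]oxy}-4-methylhex-4-enoyl]-7-methyl-6,7-dihydrooxepin-2(5H)-one | O=C1C(Br)=CCC[C@](C)(C(=O)CC/C(C)=C\CO[Si](C)(C)C(C)(C)C)O1 | intermediate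
21 | (7R)-3-bromo-7-[(1R,4Z)-6-{[tert-butyl(dimethyl)silyl]oxy}-1-hydroxy-4-methylhex-4-en-1-yl]-7-methyl-6,7-dihydrooxepin-2(5H)-one | O=C1C(Br)=CCC[C@](C)([C@H](O)CC/C(C)=C\CO[Si](C)(C)C(C)(C)C)O1 | intermediate
22 | 3-{[tert-butyl(dimethyl)silyl]oxy}propanal | CC(C)(C)[Si](C)(C)OCCC=O | starting material
23 | ethyl 2-[bis(2,2,2-trifluoroethoxy)phosphoryl]propanoate | CCOC(=O)C(C)P(=O)(OCC(F)(F)F)OCC(F)(F)F | starting material
24 | potassium 2-[bis(2,2,2-trifluoroethoxy)phosphoryl]-1-ethoxy-1-oxopropan-2-ide | CCOC(=O)[C-](C)P(=O)(OCC(F)(F)F)OCC(F)(F)F.[K+] | intermediate (not isolated)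
25 | ethyl (2Z)-5-{[tert-butyl(dimethyl)silyl]oxy}-2-methylpent-2-enoate | CCOC(=O)/C(C)=C\CCO[Si](C)(C)C(C)(C)C | intermediate
26 | (2Z)-5-{[tert-butyl(dimethyl)silyl]oxy}-2-methylpent-2-en-1-ol | OC/C(C)=C\CCO[Si](C)(C)C(C)(C)C | intermediate
27 | (2Z)-5-{[tert-butyl(dimethyl)silyl]oxy}-2-methylpent-2-en-1-yl acetate | CC(=O)OC/C(C)=C\CCO[Si](C)(C)C(C)(C)C | intermediate
28 | (2Z)-5-hydroxy-2-methylpent-2-en-1-yl acetate | CC(=O)OC/C(C)=C\CCO | intermediate
29 | (2Z)-5-iodo-2-methylpent-2-en-1-yl acetate | CC(=O)OC/C(C)=C\CCI | intermediate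
30 | [(3Z)-5-(acetyloxy)-4-methylpent-3-en-1-yl](iodido)zinc | CC(=O)OC/C(C)=C\CC[Zn]I | intermediate (not isolated)
31 | (2Z)-5-{(7R)-7-[(1R,4Z)-6-{[tert-butyl(dimethyl)silyl]oxy}-1-hydroxy-4-methylhex-4-en-1-yl]-7-methyl-2-oxo-2,5,6,7-tetrahydrooxepin-3-yl}-2-methylpent-2-en-1-yl acetate | CC(=O)OC/C(C)=C\CCC1=CCC[C@](C)([C@H](O)CC/C(C)=C\CO[Si](C)(C)C(C)(C)C)OC1=O | intermediate
32 | (2Z)-5-{(7R)-7-[(1R,4Z)-1,6-dihydroxy-4-methylhex-4-en-1-yl]-7-methyl-2-oxo-2,5,6,7-tetrahydrooxepin-3-yl}-2-methylpent-2-en-1-yl acetate | CC(=O)OC/C(C)=C\CCC1=CCC[C@](C)([C@H](O)CC/C(C)=C\CO)OC1=O | target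

**Step count and risks**

Total: 20 steps (1–6 ring and C6 aldehyde; 7–10 C1–C5 unit; 11–13 union and C6 centre; 14–18 C12–C16 unit; 19–20 end game).
Longest linear sequence: 11 steps (1–6, 11–13, 19, 20).

Step 19 (Negishi coupling). Zerovalent palladium may ionise the primary allylic acetate of reagent 30 or of the product to a π-allyl complex, which the alkylzinc would then alkylate; this would consume reagent and product in competition with oxidative addition at C11–Br. The fallback carries the C16 oxygen through the coupling as a 4-methoxybenzyl ether and acetylates afterwards. It sets out from 26: NaH and 4-methoxybenzyl chloride should give tert-butyl({(3Z)-5-[(4-methoxyphenyl)methoxy]-4-methylpent-3-en-1-yl}oxy)dimethylsilane F1. Bu4NF then removes the silyl group to give (3Z)-5-[(4-methoxyphenyl)methoxy]-4-methylpent-3-en-1-ol F2, and I2, PPh3 and imidazole convert it into 1-({[(2Z)-5-iodo-2-methylpent-2-en-1-yl]oxy}methyl)-4-methoxybenzene F3. Zinc insertion gives iodido{(3Z)-5-[(4-methoxyphenyl)methoxy]-4-methylpent-3-en-1-yl}zinc F4, which is coupled with 21 under the conditions of step 19 to (7R)-7-[(1R,4Z)-6-{[tert-butyl(dimethyl)silyl]oxy}-1-hydroxy-4-methylhex-4-en-1-yl]-3-{(3Z)-5-[(4-methoxyphenyl)methoxy]-4-methylpent-3-en-1-yl}-7-methyl-6,7-dihydrooxepin-2(5H)-one F5. DDQ in buffered wet CH2Cl2 frees (7R)-7-[(1R,4Z)-6-{[tert-butyl(dimethyl)silyl]oxy}-1-hydroxy-4-methylhex-4-en-1-yl]-3-[(3Z)-5-hydroxy-4-methylpent-3-en-1-yl]-7-methyl-6,7-dihydrooxepin-2(5H)-one F6. Acetyl chloride with 2,4,6-collidine at −78 °C should then acetylate the primary allylic hydroxyl in preference to the hindered secondary C6 hydroxyl, and the route is rejoined at 31.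

Step 13 (CBS reduction). Facial selectivity may be poor if the resident C7 centre with its acyloxy group opposes the catalyst, and borane may add to the C2=C3 alkene. The fallback sets C6 while the C5–C6 bond is formed, by a catalytic asymmetric alkylzinc addition that bypasses 19 and 20. It sets out from 17: NaI in acetone gives tert-butyl{[(2Z)-5-iodo-3-methylpent-2-en-1-yl]oxy}dimethylsilane F7. Iodine–zinc exchange with Et2Zn and catalytic CuI, followed by removal of the volatiles, gives bis[(3Z)-5-{[tert-butyl(dimethyl)silyl]oxy}-3-methylpent-3-en-1-yl]zinc F8. This is added to aldehyde 11 in toluene at −20 °C with Ti(OiPr)4 and a catalytic amount of N,N′-cyclohexane-1,2-diylbis(1,1,1-trifluoromethanesulfonamide). The ligand enantiomer is chosen to send the alkyl group to the Re face of the aldehyde, which corresponds to (6R); by analogy with simple aldehydes this is expected to be the (1S,2S) ligand. The route is rejoined at 21.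

Step 5 (Jones oxidation). In aqueous sulfuric acid the tertiary allylic C7–O bond may ionise, or the ring-opened hydroxy enal may undergo chromium-mediated allylic transposition, before the lactol is oxidised. The fallback avoids both strong acid and chromium. It sets out from 7, which is now isolated after the carbene addition, and opens it with Ag2CO3 in aqueous acetone so that water instead of methanol is captured at C20, giving lactol 9 directly. MnO2 in CH2Cl2 at rt then oxidises this allylic lactol under neutral conditions, and the route is rejoined at 10.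

Further compounds
F1 | step 19 | tert-butyl({(3Z)-5-[(4-methoxyphenyl)methoxy]-4-methylpent-3-en-1-yl}oxy)dimethylsilane | COc1ccc(COC/C(C)=C\CCO[Si](C)(C)C(C)(C)C)cc1
F2 | step 19 | (3Z)-5-[(4-methoxyphenyl)methoxy]-4-methylpent-3-en-1-ol | COc1ccc(COC/C(C)=C\CCO)cc1
F3 | step 19 | 1-({[(2Z)-5-iodo-2-methylpent-2-en-1-yl]oxy}methyl)-4-methoxybenzene | COc1ccc(COC/C(C)=C\CCI)cc1
F4 | step 19 | iodido{(3Z)-5-[(4-methoxyphenyl)methoxy]-4-methylpent-3-en-1-yl}zinc | COc1ccc(COC/C(C)=C\CC[Zn]I)cc1
F5 | step 19 | (7R)-7-[(1R,4Z)-6-{[tert-butyl(dimethyl)silyl]oxy}-1-hydroxy-4-methylhex-4-en-1-yl]-3-{(3Z)-5-[(4-methoxyphenyl)methoxy]-4-methylpent-3-en-1-yl}-7-methyl-6,7-dihydrooxepin-2(5H)-one | COc1ccc(COC/C(C)=C\CCC2=CCC[C@](C)([C@H](O)CC/C(C)=C\CO[Si](C)(C)C(C)(C)C)OC2=O)cc1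
F6 | step 19 | (7R)-7-[(1R,4Z)-6-{[tert-butyl(dimethyl)silyl]oxy}-1-hydroxy-4-methylhex-4-en-1-yl]-3-[(3Z)-5-hydroxy-4-methylpent-3-en-1-yl]-7-methyl-6,7-dihydrooxepin-2(5H)-one | OC/C(C)=C\CCC1=CCC[C@](C)([C@H](O)CC/C(C)=C\CO[Si](C)(C)C(C)(C)C)OC1=O
F7 | step 13 | tert-butyl{[(2Z)-5-iodo-3-methylpent-2-en-1-yl]oxy}dimethylsilane | CC(C)(C)[Si](C)(C)OC/C=C(C)\CCI
F8 | step 13 | bis[(3Z)-5-{[tert-butyl(dimethyl)silyl]oxy}-3-methylpent-3-en-1-yl]zinc | CC(C)(C)[Si](C)(C)OC/C=C(C)\CC[Zn]CC/C(C)=C\CO[Si](C)(C)C(C)(C)C
F0 | step 5 | none | none
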